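**Retrosynthetic overview**

1. Kweichowenol B ⇐ Si–O cleavage and hydroxyl-directed reduction of the C6 ketone of a 2-hydroxy-2-(benzoyloxymethyl)cyclohex-3-enone that already carries the C4 benzoate and a C5 silyl ether.
2. That cyclohexenone ⇐ acyloin (α-ketol) ring enlargement of a 1-(benzoyloxyacetyl)cyclopent-2-en-1-ol: the exocyclic acyl carbon (future C1) is inserted between the carbinol carbon (future C6) and the alkene carbon C2, so the five-membered carbocycle becomes the six-membered one.
3. Enabling feature: the tertiary α-ketol unit O–C–C=O, that is, the hydroxyl-bearing ring carbon of the cyclopentene with the exocyclic ketone carbon on it and the sp2 ring carbon C2 as its ring neighbour; in the target this is C1(OH)(CH2OBz) lying between C6–OH and C2=C3.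
4. The cyclopentenol ⇐ double Mitsunobu benzoylation (inversion at C4) of the deprotected ketol ⇐ dihydroxylation of the adduct of 1-ethoxyvinyllithium with the D-ribose-derived cyclopentenone acetonide.
5. Ring order: the cyclopentene ring is bought, the six-membered ring arises only in the key step, and the dioxolane is a temporary protecting ring.

Key step: step 6

Remark: locants C1–C7 are those of the target (C1 quaternary carbinol carbon, C2=C3 alkene, C4 benzoate carbon, C5 and C6 secondary carbinol carbons, C7 exocyclic CH2); enone 1 is taken as the commercial D-ribose-derived enantiomer.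

**Route**

Step 1
Reactants: 1 (3aR,6aR)-2,2-dimethyl-3a,6a-dihydro-4H-cyclopenta[d][1,3]dioxol-4-one; 2 ethyl vinyl ether
Product: 4 (3aR,4S,6aR)-4-(1-ethoxyethenyl)-2,2-dimethyl-3a,6a-dihydro-4H-cyclopenta[d][1,3]dioxol-4-ol, via 1-ethoxyvinyllithium 3 (not isolated)
Conditions: 2, t-BuLi, THF, −78 to 0 °C; then 1, −78 °C; H2O
Reagents that add atoms: none
Why: 1,2-addition of an α-lithiated enol ether (acyl anion equivalent) to the enone carbonyl should occur on the convex face, anti to the cis-fused dioxolane, which sets the tertiary carbinol with its OH cis to both acetal oxygens.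

Step 2
Reactants: 4
Product: 6 2-hydroxy-1-[(3aR,4S,6aR)-4-hydroxy-2,2-dimethyl-3a,6a-dihydro-4H-cyclopenta[d][1,3]dioxol-4-yl]ethan-1-one, via ethyl hemiketal 5 (not isolated)
Conditions: OsO4 (2 mol %), NMO, acetone/H2O, 0 °C
Reagents that add atoms: osmium tetroxide, O=[Os](=O)(=O)=O (catalytic, transfers both new oxygen atoms); N-methylmorpholine N-oxide, C[N+]1([O-])CCOCC1 (stoichiometric oxygen source)
Why: Upjohn dihydroxylation should take the electron-rich 1,1-disubstituted enol ether in preference to the hindered ring alkene flanked by two oxygenated carbons, and the hemiketal then loses ethanol to give the hydroxyacetyl ketone; no stereocentre is formed.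

Step 3
Reactants: 6
Product: 7 2-hydroxy-1-[(1S,4R,5R)-1,4,5-trihydroxycyclopent-2-en-1-yl]ethan-1-one
Conditions: AcOH/H2O (4:1), 45 °C
Reagents that add atoms: none
Why: Acid hydrolysis of the isopropylidene acetal frees the cis-4,5-diol without touching a stereocentre.

Step 4
Reactants: 7
Product: 8 2-[(1S,4S,5R)-4-(benzoyloxy)-1,5-dihydroxycyclopent-2-en-1-yl]-2-oxoethyl benzoate
Conditions: PhCO2H, PPh3, DIAD (2.4 equiv each), THF, 0 °C to rt
Reagents that add atoms: benzoic acid, O=C(O)c1ccccc1
Why: Double Mitsunobu esterification: the primary alcohol is benzoylated and the allylic C4 alcohol is displaced by benzoate in an SN2 reaction with inversion, which puts the C4 benzoate trans to the C5 hydroxyl, while the C5 hydroxyl next to the quaternary carbon and the tertiary hydroxyl are too hindered to be displaced.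

Step 5
Reactants: 8
Product: 9 2-[(1S,4S,5R)-4-(benzoyloxy)-1-hydroxy-5-(triethylsilyloxy)cyclopent-2-en-1-yl]-2-oxoethyl benzoate
Conditions: TESCl, imidazole, DMF, 0 °C
Reagents that add atoms: chlorotriethylsilane, CC[Si](Cl)(CC)CC
Why: Silylation with a silyl chloride and imidazole should take the only remaining secondary hydroxyl, which leaves the tertiary hydroxyl free for chelation in the next step and blocks enediol isomerisation of the later ketone.

Step 6
Reactants: 9
Product: 10 [(1R,4S,5R)-4-(benzoyloxy)-1-hydroxy-6-oxo-5-(triethylsilyloxy)cyclohex-2-en-1-yl]methyl benzoate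
Conditions: Zn(OTf)2 (20 mol %), PhMe, 80 °C
Reagents that add atoms: none
Why: The zinc cation should bind the tertiary hydroxyl and the ketone oxygen of the O–C–C=O unit in a syn-periplanar five-membered chelate, which polarises the exocyclic carbonyl; the ring alkene carbon C2 then shifts suprafacially from the carbinol carbon to the acyl carbon while the carbinol carbon becomes the C6 ketone, so that the acyl carbon enters the ring as C1. The closest known reaction type is the Lewis-acid α-ketol (acyloin) rearrangement with ring enlargement, as in the D-homoannulation of 17-hydroxy-20-ketosteroids and the conversion of 1-acylcyclopentanols into 2-hydroxy-2-substituted cyclohexanones. The six-membered ring is not closed by a cyclisation: it forms by ring expansion, the bond from the carbinol carbon to C2 being exchanged for the C1–C2 bond in one concerted 1,2-shift. The new stereocentre C1 is set by chirality transfer from the carbinol stereocentre, which is destroyed: in the chelate the carbonyl oxygen stays on the face of the former C–OH bond, so the C1 hydroxyl ends cis to the C5 silyloxy group and trans to the C4 benzoate, with CH2OBz on the opposite face. The step needs migration of the alkenyl carbon C2 and not of the oxygen-bearing carbon C5, which the higher migratory aptitude of an sp2 carbon (π participation in the bridged transition state) and the inductive deactivation of C5 by its silyloxy group and the neighbouring benzoate should secure. It also needs kinetic control against an onward shift to a conjugated enone, which the poor migratory aptitude of the CH2OBz group and the relief of cyclopentene strain and eclipsing should secure.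

Step 7
Reactants: 10
Product: 11 [(1R,4S,5S,6S)-4-(benzoyloxy)-1,6-dihydroxy-5-(triethylsilyloxy)cyclohex-2-en-1-yl]methyl benzoate
Conditions: Me4NBH(OAc)3, MeCN/AcOH (1:1), −20 °C
Reagents that add atoms: none
Why: Hydroxyl-directed reduction of the Evans–Saksena type: the borohydride is bound by the free tertiary C1 hydroxyl and should deliver hydride to the same face of the C6 ketone, which gives the 1,6-trans diol with C6–OH anti to both neighbouring oxygens (axial attack anti to the axial CH2OBz group leads to the same result).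

Step 8
Reactants: 11
Product: 12 kweichowenol B, [(1R,4S,5S,6S)-4-(benzoyloxy)-1,5,6-trihydroxycyclohex-2-en-1-yl]methyl benzoate
Conditions: HF·pyridine, THF, 0 °C to rt
Reagents that add atoms: none
Why: Acidic fluoride should cleave the secondary Si–O bond under conditions in which benzoates neither hydrolyse nor migrate; no stereocentre is touched.

**Compound list**

1 | (3aR,6aR)-2,2-dimethyl-3a,6a-dihydro-4H-cyclopenta[d][1,3]dioxol-4-one | CC1(C)O[C@@H]2C=CC(=O)[C@@H]2O1 | starting material
2 | ethyl vinyl ether | C=COCC | starting material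
3 | 1-ethoxyvinyllithium | [Li]C(=C)OCC | intermediate
4 | (3aR,4S,6aR)-4-(1-ethoxyethenyl)-2,2-dimethyl-3a,6a-dihydro-4H-cyclopenta[d][1,3]dioxol-4-ol | C=C(OCC)[C@]1(O)C=C[C@H]2OC(C)(C)O[C@@H]12 | intermediate
5 | 1-ethoxy-1-[(3aR,4S,6aR)-4-hydroxy-2,2-dimethyl-3a,6a-dihydro-4H-cyclopenta[d][1,3]dioxol-4-yl]ethane-1,2-diol (ethyl hemiketal, both epimers at the hemiketal carbon) | CCOC(O)(CO)[C@]1(O)C=C[C@H]2OC(C)(C)O[C@@H]12 | intermediate
6 | 2-hydroxy-1-[(3aR,4S,6aR)-4-hydroxy-2,2-dimethyl-3a,6a-dihydro-4H-cyclopenta[d][1,3]dioxol-4-yl]ethan-1-one | OCC(=O)[C@]1(O)C=C[C@H]2OC(C)(C)O[C@@H]12 | intermediate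
7 | 2-hydroxy-1-[(1S,4R,5R)-1,4,5-trihydroxycyclopent-2-en-1-yl]ethan-1-one | OCC(=O)[C@]1(O)C=C[C@@H](O)[C@H]1O | intermediate
8 | 2-[(1S,4S,5R)-4-(benzoyloxy)-1,5-dihydroxycyclopent-2-en-1-yl]-2-oxoethyl benzoate | O=C(OCC(=O)[C@]1(O)C=C[C@H](OC(=O)c2ccccc2)[C@H]1O)c1ccccc1 | intermediate
9 | 2-[(1S,4S,5R)-4-(benzoyloxy)-1-hydroxy-5-(triethylsilyloxy)cyclopent-2-en-1-yl]-2-oxoethyl benzoate | O=C(OCC(=O)[C@]1(O)C=C[C@H](OC(=O)c2ccccc2)[C@H]1O[Si](CC)(CC)CC)c1ccccc1 | intermediate
10 | [(1R,4S,5R)-4-(benzoyloxy)-1-hydroxy-6-oxo-5-(triethylsilyloxy)cyclohex-2-en-1-yl]methyl benzoate | O=C(OC[C@]1(O)C=C[C@H](OC(=O)c2ccccc2)[C@@H](O[Si](CC)(CC)CC)C1=O)c1ccccc1 | intermediate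
11 | [(1R,4S,5S,6S)-4-(benzoyloxy)-1,6-dihydroxy-5-(triethylsilyloxy)cyclohex-2-en-1-yl]methyl benzoate | O=C(OC[C@]1(O)C=C[C@H](OC(=O)c2ccccc2)[C@@H](O[Si](CC)(CC)CC)[C@@H]1O)c1ccccc1 | intermediate
12 | kweichowenol B, [(1R,4S,5S,6S)-4-(benzoyloxy)-1,5,6-trihydroxycyclohex-2-en-1-yl]methyl benzoate | O=C(OC[C@]1(O)C=C[C@H](OC(=O)c2ccccc2)[C@@H](O)[C@@H]1O)c1ccccc1 | target

**Step count and risks**

Total step count: 8. Longest linear sequence: 8 steps (1 to 12).

The three steps most likely to fail:

Step 6. What may go wrong: the oxygen-bearing ring carbon C5 migrates in competition with the alkenyl carbon, or the allylic benzoate is lost by ionisation or by β-elimination from the β-benzoyloxy ketone under Lewis acid and heat. The fallback moves the ring enlargement to the acetonide stage and the C4 inversion to the end. There the ring carries no ester, the β-oxygen of the product ketone is an acetal oxygen that does not leave, and C5 is a dioxolane carbon whose oxygen lone pairs are shared with the acetal carbon. It sets out from 6. Selective benzoylation of the primary hydroxyl (BzCl, 2,4,6-collidine, CH2Cl2, −20 °C) should give 2-[(3aR,4S,6aR)-4-hydroxy-2,2-dimethyl-3a,6a-dihydro-4H-cyclopenta[d][1,3]dioxol-4-yl]-2-oxoethyl benzoate F1. The chelation-controlled acyloin ring enlargement (Zn(OTf)2, PhMe, 80 °C) should then give [(1R,4R,5R)-1-hydroxy-4,5-(isopropylidenedioxy)-6-oxocyclohex-2-en-1-yl]methyl benzoate F2. Hydroxyl-directed reduction (Me4NBH(OAc)3, MeCN/AcOH) should give [(1R,4R,5S,6S)-1,6-dihydroxy-4,5-(isopropylidenedioxy)cyclohex-2-en-1-yl]methyl benzoate F3, and AcOH/H2O should give [(1R,4R,5R,6S)-1,4,5,6-tetrahydroxycyclohex-2-en-1-yl]methyl benzoate F4. A Mitsunobu reaction at the allylic C4 hydroxyl (PPh3, DIAD, excess PhCO2H, THF, −20 °C, so that esterification outruns epoxide closure of the trans diols) should then give, with inversion, 12, where the fallback comes back to the route.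

Step 4. What may go wrong: the displacement at C4 is not clean, through poor site selectivity between the two secondary hydroxyls, allylic transposition (SN2′) or elimination towards a cyclopentadiene. The fallback replaces the Mitsunobu inversion by opening of a cyclic sulfite. It sets out from 7. Selective benzoylation of the primary hydroxyl (BzCl, 2,4,6-collidine, CH2Cl2, −20 °C) should give 2-oxo-2-[(1S,4R,5R)-1,4,5-trihydroxycyclopent-2-en-1-yl]ethyl benzoate F5. SOCl2 and Et3N (CH2Cl2, 0 °C) should convert the cis-4,5-diol into the cyclic sulfite 2-[(3aR,4S,6aR)-4-hydroxy-2-oxido-3a,6a-dihydro-4H-cyclopenta[d][1,3,2]dioxathiol-4-yl]-2-oxoethyl benzoate F6. PhCO2Cs in DMF (60 °C) should open the sulfite at the allylic carbon C4 with inversion, and acidic work-up should hydrolyse the sulfite monoester to give 8, where the fallback comes back to the route.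

Step 2. What may go wrong: over-oxidation by dihydroxylation of the ring alkene beside the enol ether, or hydrolysis of the enol ether to the methyl ketone before it is oxidised. The fallback brings in the two-carbon unit at the right oxidation level, so that no alkene has to be oxidised. It sets out from 1. Addition of 2-lithio-2-[(tert-butyldimethylsilyloxy)methyl]-1,3-dithiane (from the dithiane and n-BuLi, THF, −30 °C; then 1, −78 °C) should give (3aR,4S,6aR)-4-{2-[(tert-butyldimethylsilyloxy)methyl]-1,3-dithian-2-yl}-2,2-dimethyl-3a,6a-dihydro-4H-cyclopenta[d][1,3]dioxol-4-ol F7. Dethioacetalisation (MeI, CaCO3, MeCN/H2O) should give 2-(tert-butyldimethylsilyloxy)-1-[(3aR,4S,6aR)-4-hydroxy-2,2-dimethyl-3a,6a-dihydro-4H-cyclopenta[d][1,3]dioxol-4-yl]ethan-1-one F8. HF·pyridine (THF, 0 °C) should then remove the silyl group to give 6, where the fallback comes back to the route.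

**Further compounds**

F1 | step 6 | 2-[(3aR,4S,6aR)-4-hydroxy-2,2-dimethyl-3a,6a-dihydro-4H-cyclopenta[d][1,3]dioxol-4-yl]-2-oxoethyl benzoate | O=C(OCC(=O)[C@]1(O)C=C[C@H]2OC(C)(C)O[C@@H]12)c1ccccc1
F2 | step 6 | [(1R,4R,5R)-1-hydroxy-4,5-(isopropylidenedioxy)-6-oxocyclohex-2-en-1-yl]methyl benzoate | O=C(OC[C@]1(O)C=C[C@H]2OC(C)(C)O[C@H]2C1=O)c1ccccc1
F3 | step 6 | [(1R,4R,5S,6S)-1,6-dihydroxy-4,5-(isopropylidenedioxy)cyclohex-2-en-1-yl]methyl benzoate | O=C(OC[C@]1(O)C=C[C@H]2OC(C)(C)O[C@H]2[C@@H]1O)c1ccccc1
F4 | step 6 | [(1R,4R,5R,6S)-1,4,5,6-tetrahydroxycyclohex-2-en-1-yl]methyl benzoate | O=C(OC[C@]1(O)C=C[C@@H](O)[C@@H](O)[C@@H]1O)c1ccccc1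
F5 | step 4 | 2-oxo-2-[(1S,4R,5R)-1,4,5-trihydroxycyclopent-2-en-1-yl]ethyl benzoate | O=C(OCC(=O)[C@]1(O)C=C[C@@H](O)[C@H]1O)c1ccccc1
F6 | step 4 | 2-[(3aR,4S,6aR)-4-hydroxy-2-oxido-3a,6a-dihydro-4H-cyclopenta[d][1,3,2]dioxathiol-4-yl]-2-oxoethyl benzoate (cyclic sulfite, both epimers at sulfur) | O=C(OCC(=O)[C@]1(O)C=C[C@H]2OS(=O)O[C@@H]12)c1ccccc1
F7 | step 2 | (3aR,4S,6aR)-4-{2-[(tert-butyldimethylsilyloxy)methyl]-1,3-dithian-2-yl}-2,2-dimethyl-3a,6a-dihydro-4H-cyclopenta[d][1,3]dioxol-4-ol | CC(C)(C)[Si](C)(C)OCC1(SCCCS1)[C@]1(O)C=C[C@H]2OC(C)(C)O[C@@H]12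
F8 | step 2 | 2-(tert-butyldimethylsilyloxy)-1-[(3aR,4S,6aR)-4-hydroxy-2,2-dimethyl-3a,6a-dihydro-4H-cyclopenta[d][1,3]dioxol-4-yl]ethan-1-one | CC(C)(C)[Si](C)(C)OCC(=O)[C@]1(O)C=C[C@H]2OC(C)(C)O[C@@H]12
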